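(The numbers are invented; the flask was simulated.)

The starting material charged to a flask is conserved: it stays as itself or stands as open intermediate, target, uncatalysed product or trapped intermediate, and the catalyst intermediate can hold no more than 0.111% of it. So I reckon the open intermediate as what the other shares leave.

    starting material + free catalyst → free catalyst + open intermediate (k1 = 16 M⁻¹ s⁻¹)
    second catalyst + open intermediate ⇌ catalyst intermediate (K2 = 720 M⁻¹, k2 = 49000 M⁻¹ s⁻¹)
    coupling partner + catalyst intermediate → second catalyst + target (k3 = 9.7 M⁻¹ s⁻¹)
    starting material + coupling partner → uncatalysed product (k4 = 0.16 M⁻¹ s⁻¹)
    open intermediate + capture agent → trapped intermediate (k5 = 23 M⁻¹ s⁻¹)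

common to all: capture agent 7.60 mM; free catalyst 7.6 mM; second catalyst 84 µM

| run | starting material | coupling partner | time | remark |
|---|---|---|---|---|
| green | 0.076 M | 0.190 M | 2.0 min | a closed flask charged with all of it at once and left for 2.0 min |
| grey | 0.076 M | 0.190 M |  | a single well-mixed tank run continuously and read at steady state, 2.0 min in it on average |
| teal | 0.076 M (fed, over 2.00 min) | 0.190 M | 2.0 min | a stirred flask in which starting material is dosed at a steady rate over 2.00 min without added volume, worked up at 2.0 min |
| amber | 0.076 M | 0.190 M (fed, over 2.00 min) | 2.0 min | a stirred flask in which coupling partner is dosed at a steady rate over 2.00 min without added volume, worked up at 2.0 min |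

- the stated concentrations are those of everything mixed, before any reaction; amounts are the same in each set-up
- the feed brings no volume worth counting
- run time (green): 2.0 min

- the set-up with the highest amount of open intermediate at the outlet or at the end, in percent of the starting material put in ("none" if the first two lie within 2 percentage points) (green / grey / teal / amber / none)
- amount of open intermediate at the outlet or at the end, in percent of the starting material put in, green
- amount of open intermediate at the outlet or at the end, in percent of the starting material put in, grey
- amount of open intermediate at the outlet or at the end, in percent of the starting material put in, teal
- amount of open intermediate at the outlet or at the end, in percent of the starting material put in, amber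

Starting material has two exits, opening on free catalyst and direct reaction with coupling partner. I fold them into one selectivity factor S 4.00, the opening constant times c(free catalyst) divided by the side-reaction constant times the c(coupling partner) that the starting material meets. The symmetric case is S of 1, an even split, and the uncatalysed share is 1/(1+S).

As charged, S is 4.00, so that share is 20.0%; opening has the shorter half-life, 0.095 min against 0.38 min. Teal doses starting material and grey is a tank read at steady state; I place both with green, at S as charged. In amber the coupling partner arrives at 0.0950 M min⁻¹, and over the opening lifetime of 8.22 s I reckon 0.0130 M gathers. S there is 58.4 and the share 1.68%.

Is one number enough? No. S puts the uncatalysed share of amber 18 percentage points lower than that of green, but coupling counts too. I assume the second catalyst stands as catalyst intermediate, the resting state, which gives an estimate of target of 24.4% in green, with coupling partner taken at its charge, and 12.2% in amber, where I take coupling partner to average half its charge. Capture agent takes 10.0%. My tally is 45.6% for green and 76.1% for amber.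

The forecast, higher than my tally for green, gives 51% for green, 47.9% for grey, 47.4% for teal and 76.2% for amber, names amber, and holds that “Dosing the coupling partner starves both the uncatalysed side reaction and the coupling step”.

The simulation gives 49.8% for green, 47.9% for grey, 48.3% for teal and 76.9% for amber, so amber stands highest.

Green holds 0.0129% of starting material at 1.00 min, and its uncatalysed product ends at 19.3% against my 20.0%; in amber it ends at 1.59% against my 1.68%. The neighbour is teal with 0.030 M of capture agent. Capture agent does not enter S, so S stays 4.00 there; with 5.61% of starting material left, I reckon 18.9% of uncatalysed product, and that neighbour holds 18.0%, as teal holds 17.8%. Its trapped intermediate stands at 39.5%, and its open intermediate at 23.6%.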